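**Remark on the structure:** the target is read as (1R,5S)-5-bromo-2-[(1R)-1-bromo-2-chloroethyl]-4,4-dimethylcyclohex-2-en-1-yl acetate, with acetate and ring bromine cis. Ring atoms are called C1 (OAc) to C6 and the side chain C1′ (CHBr) and C2′ (CH2Cl) throughout, also for the ketone intermediates.

**Assumption:** the CuCl/(R,R)-bisphosphine catalyst of step 6 is taken to deliver boron to the face that gives the 5R boronate; if the sense proves opposite, the (S,S)-ligand is used without other change.

## Retrosynthetic overview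

1. End game: C1′–Br by Appel inversion of the (S)-carbinol, C1–OAc by acylation, ring C5–Br by invertive bromodeboronation of a C5 boronate, C1–OH by CBS reduction of the ring ketone.
2. The C5 boronate comes from enantioselective conjugate borylation of a cross-conjugated 4,4-dimethylcyclohexa-2,5-dienone, made by dehydrogenation of the corresponding 2-substituted 4,4-dimethylcyclohex-2-enone.
3. Key disconnection: this enone is cut at C4–C5 and at C2=C3 into isobutyraldehyde (C4, C3 and both methyls) and a six-carbon vinyl ketone (C5, C6, C1, C2, C1′, C2′). One enamine Michael/aldol-condensation flask forms the only ring, the quaternary carbon and the ring alkene, and completes the ten-carbon skeleton.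
4. Enabling feature: in the cyclohexene ring the hydrogen-free quaternary C4 lies between the vinylic C3–H and C5, and the oxygenated C1 is joined to C3 through C2. This is the pattern of a 4,4-dimethylcyclohex-2-enone, so isobutyraldehyde (one α-hydrogen, C4 = its α-carbon, C3 = its formyl carbon) can annulate in only one sense.
5. The vinyl ketone is taken from the chiral pool: C4, C3, C2 and C1 of ethyl (S)-4-chloro-3-hydroxybutanoate become C2′ (with its chlorine), C1′ (oxygen stereocentre, later inverted to bromide), C2 and C1.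

Key step: step 4

## Route

Step 1
Reactants: 1 ethyl (3S)-4-chloro-3-hydroxybutanoate
Product: 2 ethyl (3S)-3-[(tert-butyldimethylsilyl)oxy]-4-chlorobutanoate
Conditions: TBSCl, imidazole, DMF, 0 °C to rt
Reagents that add atoms: tert-butyldimethylsilyl chloride, CC(C)(C)[Si](C)(C)Cl
Why: Imidazole-promoted silylation of a secondary alcohol (silyl ether protection) should proceed without touching the stereocentre and masks the hydroxyl against the organomagnesium steps.

Step 2
Reactants: 2 ethyl (3S)-3-[(tert-butyldimethylsilyl)oxy]-4-chlorobutanoate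
Product: 3 (3S)-3-[(tert-butyldimethylsilyl)oxy]-4-chloro-N-methoxy-N-methylbutanamide
Conditions: MeNH(OMe)·HCl, i-PrMgCl, THF, −20 °C
Reagents that add atoms: N,O-dimethylhydroxylamine hydrochloride, CNOC.Cl
Why: Aminolysis of the ester by the chloromagnesium amide of N,O-dimethylhydroxylamine (Weinreb amide formation) should be faster at −20 °C than enolisation, so the β-silyloxy group is not eliminated and the stereocentre is retained.

Step 3
Reactants: 3 (3S)-3-[(tert-butyldimethylsilyl)oxy]-4-chloro-N-methoxy-N-methylbutanamide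
Product: 4 (5S)-5-[(tert-butyldimethylsilyl)oxy]-6-chlorohex-1-en-3-one
Conditions: CH2=CHMgBr, THF, −20 to 0 °C; inverse quench into cold 1 M HCl
Reagents that add atoms: vinylmagnesium bromide, C=C[Mg]Br
Why: Weinreb ketone synthesis: the chelated tetrahedral adduct stops at mono-addition and collapses to the vinyl ketone only on the cold acidic inverse quench, which also keeps the released amine protonated so that it cannot add back to the enone.

Step 4
Reactants: 4 (5S)-5-[(tert-butyldimethylsilyl)oxy]-6-chlorohex-1-en-3-one, 5 isobutyraldehyde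
Product: 8 2-[(1S)-1-[(tert-butyldimethylsilyl)oxy]-2-chloroethyl]-4,4-dimethylcyclohex-2-en-1-one, via enamine 6 (not isolated), via keto aldehyde 7 (not isolated)
Conditions: 5, pyrrolidine, 4 Å MS, PhMe, rt; then 4, 0 °C to rt; then AcOH/NaOAc/H2O, 60 °C
Reagents that add atoms: none
Why: Stork enamine version of the Robinson annulation: enamine 6 attacks the terminal vinyl carbon of 4 with its β-carbon (future C4) to create the C4–C5 bond and the quaternary centre, buffered hydrolysis releases keto aldehyde 7, and the enol of the ketone on its C2 flank then adds to the neopentyl aldehyde (future C3) and the aldol loses water to give the C2=C3 enone. The closest known reaction is the enamine annulation of isobutyraldehyde with methyl vinyl ketone to 4,4-dimethylcyclohex-2-en-1-one, the vinyl ketone here differing only by a branched α′-substituent. The single ring closes in a 6-(enolendo)-exo-trig aldol step. No new stereocentre is created and the side-chain stereocentre, which carries no enolisable hydrogen, is carried through unchanged. The step needs chemoselectivity and regioselectivity, and the substrates secure both: isobutyraldehyde has a single α-hydrogen, so 7 cannot enolise on its aldehyde side and acts only as the electrophile, while of the two ketone α-carbons only C2 can reach the aldehyde through a six-membered transition state (C6 would close a four-membered ring). The weakly acidic acetate buffer is chosen so that cyclodehydration outruns β-elimination of the silyloxy group, and dehydration can only give the C2=C3 alkene because C4 bears no hydrogen.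

Step 5
Reactants: 8 2-[(1S)-1-[(tert-butyldimethylsilyl)oxy]-2-chloroethyl]-4,4-dimethylcyclohex-2-en-1-one
Product: 9 2-[(1S)-1-[(tert-butyldimethylsilyl)oxy]-2-chloroethyl]-4,4-dimethylcyclohexa-2,5-dien-1-one
Conditions: IBX (2-iodoxybenzoic acid), DMSO/PhMe, 70 °C
Reagents that add atoms: none
Why: IBX dehydrogenation of a ketone through its enol (a known route from cyclohexenones to cross-conjugated dienones) can only desaturate C5–C6 because C4 is quaternary, and silyl ether and alkyl chloride are inert to the oxidant.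

Step 6
Reactants: 9 2-[(1S)-1-[(tert-butyldimethylsilyl)oxy]-2-chloroethyl]-4,4-dimethylcyclohexa-2,5-dien-1-one
Product: 10 (5R)-2-[(1S)-1-[(tert-butyldimethylsilyl)oxy]-2-chloroethyl]-4,4-dimethyl-5-(4,4,5,5-tetramethyl-1,3,2-dioxaborolan-2-yl)cyclohex-2-en-1-one
Conditions: B2pin2, CuCl (5 mol%), (R,R)-2,3-bis(tert-butylmethylphosphino)quinoxaline, NaOt-Bu (10 mol%), MeOH, THF, 0 °C
Reagents that add atoms: bis(pinacolato)diboron, CC1(C)OB(OC1(C)C)B1OC(C)(C)C(C)(C)O1
Why: Copper-catalysed enantioselective conjugate borylation of a cyclic enone: the borylcopper species adds boron to C5 of the unsubstituted enone arm (the C2=C3 arm is α-branched and much less electrophilic), the C2-symmetric bisphosphine selects the face to set C5 as R, and methanol protonates the copper enolate.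

Step 7
Reactants: 10 (5R)-2-[(1S)-1-[(tert-butyldimethylsilyl)oxy]-2-chloroethyl]-4,4-dimethyl-5-(4,4,5,5-tetramethyl-1,3,2-dioxaborolan-2-yl)cyclohex-2-en-1-one
Product: 11 (1R,5R)-2-[(1S)-1-[(tert-butyldimethylsilyl)oxy]-2-chloroethyl]-4,4-dimethyl-5-(4,4,5,5-tetramethyl-1,3,2-dioxaborolan-2-yl)cyclohex-2-en-1-ol
Conditions: (S)-2-methyl-CBS-oxazaborolidine (20 mol%), catecholborane, PhMe, −78 °C
Reagents that add atoms: none
Why: CBS reduction under reagent control: in the usual transition-state model the alkenyl C2 flank is the large group and the C6 methylene the small one, so the (S)-catalyst should deliver hydride to give the 1R allylic alcohol (oxygen trans to boron) with 1,2-selectivity, the boronic ester being inert to catecholborane.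

Step 8
Reactants: 11 (1R,5R)-2-[(1S)-1-[(tert-butyldimethylsilyl)oxy]-2-chloroethyl]-4,4-dimethyl-5-(4,4,5,5-tetramethyl-1,3,2-dioxaborolan-2-yl)cyclohex-2-en-1-ol
Product: 12 trimethylsilyl ether of 11 at the C1 oxygen, (1R,5R), side chain (1S)
Conditions: TMSCl, imidazole, CH2Cl2, 0 °C
Reagents that add atoms: chlorotrimethylsilane, C[Si](C)(C)Cl
Why: Routine silylation gives a trimethylsilyl ether that shields the hydroxyl from the aryllithium and from NBS in the next step and falls off on mild acid work-up while the tert-butyldimethylsilyl ether stays.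

Step 9
Reactants: 12 trimethylsilyl ether of 11
Product: 15 (1R,5S)-5-bromo-2-[(1S)-1-[(tert-butyldimethylsilyl)oxy]-2-chloroethyl]-4,4-dimethylcyclohex-2-en-1-ol, via aryl boronate complex 13 (not isolated), via silyl ether bromide 14 (not isolated)
Conditions: 3,5-(CF3)2C6H3Br, n-BuLi, THF, −78 °C; then 12; then NBS, THF, −78 °C; then 1 M HCl, THF, 0 °C
Reagents that add atoms: N-bromosuccinimide, O=C1CCC(=O)N1Br
Why: Stereoinvertive halodeboronation of a secondary pinacol boronic ester: the electron-poor aryllithium adds to boron to give boronate complex 13, whose C5–B bond is attacked by NBS from the rear (SE2 with inversion; the bis(trifluoromethyl)phenyl group disfavours electron transfer and arene bromination), so that 5R C–B becomes 5S C–Br cis to the C1 oxygen, and dilute acid then cleaves only the trimethylsilyl ether of 14.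

Step 10
Reactants: 15 (1R,5S)-5-bromo-2-[(1S)-1-[(tert-butyldimethylsilyl)oxy]-2-chloroethyl]-4,4-dimethylcyclohex-2-en-1-ol
Product: 16 (1R,5S)-5-bromo-2-[(1S)-1-[(tert-butyldimethylsilyl)oxy]-2-chloroethyl]-4,4-dimethylcyclohex-2-en-1-yl acetate
Conditions: Ac2O, pyridine, DMAP (cat.), CH2Cl2, 0 °C to rt
Reagents that add atoms: acetic anhydride, CC(=O)OC(C)=O
Why: DMAP-catalysed acylation of the secondary allylic alcohol proceeds with retention at C1, and the neopentyl secondary bromide does not react with pyridine under these conditions.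

Step 11
Reactants: 16 (1R,5S)-5-bromo-2-[(1S)-1-[(tert-butyldimethylsilyl)oxy]-2-chloroethyl]-4,4-dimethylcyclohex-2-en-1-yl acetate
Product: 17 (1R,5S)-5-bromo-2-[(1S)-2-chloro-1-hydroxyethyl]-4,4-dimethylcyclohex-2-en-1-yl acetate
Conditions: HF·pyridine, THF, 0 °C to rt
Reagents that add atoms: none
Why: Fluoride-mediated cleavage of the silyl ether under slightly acidic conditions (desilylation) leaves acetate, both halides and the alkene intact and avoids base-promoted acetyl migration to the liberated hydroxyl.

Step 12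
Reactants: 17 (1R,5S)-5-bromo-2-[(1S)-2-chloro-1-hydroxyethyl]-4,4-dimethylcyclohex-2-en-1-yl acetate
Product: 18 (1R,5S)-5-bromo-2-[(1R)-1-bromo-2-chloroethyl]-4,4-dimethylcyclohex-2-en-1-yl acetate (CNP0213819.1)
Conditions: PPh3, CBr4, CH2Cl2, −20 to 0 °C
Reagents that add atoms: carbon tetrabromide, BrC(Br)(Br)Br
Why: Appel reaction: the alkoxyphosphonium ion of the secondary allylic alcohol is displaced by bromide in an SN2 step with inversion, turning the (S)-carbinol into the (R)-bromide, while SN2′ attack at C3 is blocked by the adjacent quaternary C4 and the β-chlorine disfavours ionisation.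

## Compound list

1 | ethyl (3S)-4-chloro-3-hydroxybutanoate | CCOC(=O)C[C@H](O)CCl | starting material
2 | ethyl (3S)-3-[(tert-butyldimethylsilyl)oxy]-4-chlorobutanoate | CCOC(=O)C[C@H](O[Si](C)(C)C(C)(C)C)CCl | intermediate
3 | (3S)-3-[(tert-butyldimethylsilyl)oxy]-4-chloro-N-methoxy-N-methylbutanamide | CON(C)C(=O)C[C@H](O[Si](C)(C)C(C)(C)C)CCl | intermediate
4 | (5S)-5-[(tert-butyldimethylsilyl)oxy]-6-chlorohex-1-en-3-one | C=CC(=O)C[C@H](O[Si](C)(C)C(C)(C)C)CCl | intermediate
5 | isobutyraldehyde (2-methylpropanal) | CC(C)C=O | starting material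
6 | 1-(2-methylprop-1-en-1-yl)pyrrolidine | CC(C)=CN1CCCC1 | intermediate
7 | (7S)-7-[(tert-butyldimethylsilyl)oxy]-8-chloro-2,2-dimethyl-5-oxooctanal | O=CC(C)(C)CCC(=O)C[C@H](O[Si](C)(C)C(C)(C)C)CCl | intermediate
8 | 2-[(1S)-1-[(tert-butyldimethylsilyl)oxy]-2-chloroethyl]-4,4-dimethylcyclohex-2-en-1-one | O=C1CCC(C)(C)C=C1[C@H](O[Si](C)(C)C(C)(C)C)CCl | intermediate
9 | 2-[(1S)-1-[(tert-butyldimethylsilyl)oxy]-2-chloroethyl]-4,4-dimethylcyclohexa-2,5-dien-1-one | O=C1C=CC(C)(C)C=C1[C@H](O[Si](C)(C)C(C)(C)C)CCl | intermediate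
10 | (5R)-2-[(1S)-1-[(tert-butyldimethylsilyl)oxy]-2-chloroethyl]-4,4-dimethyl-5-(4,4,5,5-tetramethyl-1,3,2-dioxaborolan-2-yl)cyclohex-2-en-1-one | O=C1C[C@@H](B2OC(C)(C)C(C)(C)O2)C(C)(C)C=C1[C@H](O[Si](C)(C)C(C)(C)C)CCl | intermediate
11 | (1R,5R)-2-[(1S)-1-[(tert-butyldimethylsilyl)oxy]-2-chloroethyl]-4,4-dimethyl-5-(4,4,5,5-tetramethyl-1,3,2-dioxaborolan-2-yl)cyclohex-2-en-1-ol | O[C@@H]1C[C@@H](B2OC(C)(C)C(C)(C)O2)C(C)(C)C=C1[C@H](O[Si](C)(C)C(C)(C)C)CCl | intermediate
12 | trimethylsilyl ether of 11 at the C1 oxygen, (1R,5R), side chain (1S) | C[Si](C)(C)O[C@@H]1C[C@@H](B2OC(C)(C)C(C)(C)O2)C(C)(C)C=C1[C@H](O[Si](C)(C)C(C)(C)C)CCl | intermediate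
13 | lithium boronate complex of 12 carrying a 3,5-bis(trifluoromethyl)phenyl group on boron | [Li+].C[Si](C)(C)O[C@@H]1C[C@@H]([B-]2(OC(C)(C)C(C)(C)O2)c3cc(cc(c3)C(F)(F)F)C(F)(F)F)C(C)(C)C=C1[C@H](O[Si](C)(C)C(C)(C)C)CCl | intermediate
14 | trimethylsilyl ether of 15 at the C1 oxygen, (1R,5S), side chain (1S) | C[Si](C)(C)O[C@@H]1C[C@H](Br)C(C)(C)C=C1[C@H](O[Si](C)(C)C(C)(C)C)CCl | intermediate
15 | (1R,5S)-5-bromo-2-[(1S)-1-[(tert-butyldimethylsilyl)oxy]-2-chloroethyl]-4,4-dimethylcyclohex-2-en-1-ol | O[C@@H]1C[C@H](Br)C(C)(C)C=C1[C@H](O[Si](C)(C)C(C)(C)C)CCl | intermediate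
16 | (1R,5S)-5-bromo-2-[(1S)-1-[(tert-butyldimethylsilyl)oxy]-2-chloroethyl]-4,4-dimethylcyclohex-2-en-1-yl acetate | CC(=O)O[C@@H]1C[C@H](Br)C(C)(C)C=C1[C@H](O[Si](C)(C)C(C)(C)C)CCl | intermediate
17 | (1R,5S)-5-bromo-2-[(1S)-2-chloro-1-hydroxyethyl]-4,4-dimethylcyclohex-2-en-1-yl acetate | CC(=O)O[C@@H]1C[C@H](Br)C(C)(C)C=C1[C@H](O)CCl | intermediate
18 | (1R,5S)-5-bromo-2-[(1R)-1-bromo-2-chloroethyl]-4,4-dimethylcyclohex-2-en-1-yl acetate | CC(=O)O[C@@H]1C[C@H](Br)C(C)(C)C=C1[C@@H](Br)CCl | target

## Step count and risks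

Total step count: 12. Longest linear sequence: 12 steps (1 to 18); isobutyraldehyde 5 enters at step 4.

The three steps most likely to fail:

**Step 9 (bromodeboronation at the neopentyl C5).** Rear-side electrophilic substitution next to the quaternary C4 may be slow, so that electron-transfer bromination with scrambling at C5, or bromination of the ring alkene, competes. The fallback avoids boron altogether; it sets out from 9 and comes back at 15. Dienone 9 is treated with HBr (generated from TMSBr and MeOH, CH2Cl2, −40 °C). Bromide should add in conjugate fashion to the unsubstituted enone arm to give 5-bromo-2-[(1S)-1-[(tert-butyldimethylsilyl)oxy]-2-chloroethyl]-4,4-dimethylcyclohex-2-en-1-one F1 as a mixture of C5 epimers. CBS reduction with the (S)-catalyst and catecholborane should set C1 as R in both epimers. Chromatography then separates the cis alcohol 15 from (1R,5R)-5-bromo-2-[(1S)-1-[(tert-butyldimethylsilyl)oxy]-2-chloroethyl]-4,4-dimethylcyclohex-2-en-1-ol F2, at the cost of the material that ends as F2. Steps 10 to 12 follow unchanged.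

**Step 6 (enantioselective conjugate borylation).** The catalyst may discriminate the two faces of C5 poorly in the presence of the distant side-chain stereocentre, and protodeboronation may erode the product. The fallback replaces catalyst control by separation on the pre-installed stereocentre; it sets out from 9 and comes back at 10. Borylation with an achiral catalyst (CuCl, 4,5-bis(diphenylphosphino)-9,9-dimethylxanthene, NaOt-Bu, B2pin2, MeOH) should give 10 together with its epimer (5S)-2-[(1S)-1-[(tert-butyldimethylsilyl)oxy]-2-chloroethyl]-4,4-dimethyl-5-(4,4,5,5-tetramethyl-1,3,2-dioxaborolan-2-yl)cyclohex-2-en-1-one F3. Because of the side-chain stereocentre the two are diastereomers, and chromatography should deliver pure 10.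

**Step 4 (annulation).** Enolisation of the ketone toward C2 may trigger β-elimination of the silyloxy group before the aldol closure, and the vinyl ketone may polymerise. The fallback builds the ring first and attaches the side chain afterwards; it sets out from 5 and comes back at 8.
- Enamine annulation of 5 with methyl vinyl ketone gives 4,4-dimethylcyclohex-2-en-1-one F4.
- α-Iodination (I2, pyridine) gives 2-iodo-4,4-dimethylcyclohex-2-en-1-one F5.
- Ketalisation (ethylene glycol, TsOH) gives 6-iodo-8,8-dimethyl-1,4-dioxaspiro[4.5]dec-6-ene F6.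
- Iodine–lithium exchange (t-BuLi, THF, −78 °C) and acylation with 2-chloro-N-methoxy-N-methylacetamide give 2-chloro-1-(8,8-dimethyl-1,4-dioxaspiro[4.5]dec-6-en-6-yl)ethan-1-one F7.
- CBS reduction with the (S)-catalyst and BH3·SMe2 (alkenyl group large, chloromethyl small) should give (1S)-2-chloro-1-(8,8-dimethyl-1,4-dioxaspiro[4.5]dec-6-en-6-yl)ethan-1-ol F8.
- Silylation (TBSOTf, 2,6-lutidine) gives tert-butyl[(1S)-2-chloro-1-(8,8-dimethyl-1,4-dioxaspiro[4.5]dec-6-en-6-yl)ethoxy]dimethylsilane F9.
- Ketal hydrolysis (PPTS, wet acetone) gives 8.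

## Further compounds

F1 | step 9 | 5-bromo-2-[(1S)-1-[(tert-butyldimethylsilyl)oxy]-2-chloroethyl]-4,4-dimethylcyclohex-2-en-1-one (both C5 epimers) | O=C1CC(Br)C(C)(C)C=C1[C@H](O[Si](C)(C)C(C)(C)C)CCl
F2 | step 9 | (1R,5R)-5-bromo-2-[(1S)-1-[(tert-butyldimethylsilyl)oxy]-2-chloroethyl]-4,4-dimethylcyclohex-2-en-1-ol | O[C@@H]1C[C@@H](Br)C(C)(C)C=C1[C@H](O[Si](C)(C)C(C)(C)C)CCl
F3 | step 6 | (5S)-2-[(1S)-1-[(tert-butyldimethylsilyl)oxy]-2-chloroethyl]-4,4-dimethyl-5-(4,4,5,5-tetramethyl-1,3,2-dioxaborolan-2-yl)cyclohex-2-en-1-one | O=C1C[C@H](B2OC(C)(C)C(C)(C)O2)C(C)(C)C=C1[C@H](O[Si](C)(C)C(C)(C)C)CCl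
F4 | step 4 | 4,4-dimethylcyclohex-2-en-1-one | CC1(C)CCC(=O)C=C1
F5 | step 4 | 2-iodo-4,4-dimethylcyclohex-2-en-1-one | CC1(C)CCC(=O)C(I)=C1
F6 | step 4 | 6-iodo-8,8-dimethyl-1,4-dioxaspiro[4.5]dec-6-ene | CC1(C)CCC2(OCCO2)C(I)=C1
F7 | step 4 | 2-chloro-1-(8,8-dimethyl-1,4-dioxaspiro[4.5]dec-6-en-6-yl)ethan-1-one | CC1(C)CCC2(OCCO2)C(=C1)C(=O)CCl
F8 | step 4 | (1S)-2-chloro-1-(8,8-dimethyl-1,4-dioxaspiro[4.5]dec-6-en-6-yl)ethan-1-ol | CC1(C)CCC2(OCCO2)C(=C1)[C@H](O)CCl
F9 | step 4 | tert-butyl[(1S)-2-chloro-1-(8,8-dimethyl-1,4-dioxaspiro[4.5]dec-6-en-6-yl)ethoxy]dimethylsilane | CC1(C)CCC2(OCCO2)C(=C1)[C@H](O[Si](C)(C)C(C)(C)C)CCl
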